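**Assumption:** the stereodescriptor in the target SMILES is read as (2S); paraformaldehyde is written as its monomer, and MOMCl is used only as a protecting-group reagent.

## Retrosynthetic overview

1. Kushenol V ⇐ its tetra-MOM ether by mild acetal cleavage.
2. Ring C ⇐ one-carbon ring expansion (radical 1,2-acyl shift) of a 2-aryl-2-(iodomethyl)benzofuran-3(2H)-one; the C2–H bond is formed last by enantioselective hydrogen-atom transfer.
3. Iodomethyl ketone ⇐ C-iodomethylation of the 2-arylbenzofuranone ⇐ anionic cyclisation of a benzyl salicylate ether ⇐ Mitsunobu union of a ring A salicylate and a ring B benzyl alcohol.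
4. Both arenes ⇐ resorcinol bis-MOM ether: ring A by two directed lithiations (prenyl, CO2Me) and ester-directed C–H borylation/oxidation; ring B by dibromination, Br–Li exchange/CH2O and Cu-catalysed methoxylation.
5. Ring order: rings A and B (preformed arenes) → five-membered furanone ring → ring C by expansion.

## Route

Step 1
Reactants: 1 resorcinol
Product: 2 1,3-bis(methoxymethoxy)benzene
Conditions: NaH (2.4 equiv), MOMCl (2.4 equiv), DMF, 0 °C to rt
Reagents that add atoms: chloromethyl methyl ether, COCCl
Why: Williamson-type O-alkylation of both phenoxides gives the bis-acetal, which is stable to the organolithium and basic steps that follow.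

Step 2
Reactants: 2 1,3-bis(methoxymethoxy)benzene; 3 prenyl bromide (1-bromo-3-methylbut-2-ene)
Product: 5 1,3-bis(methoxymethoxy)-2-(3-methylbut-2-en-1-yl)benzene, via aryllithium 4 (not isolated)
Conditions: n-BuLi, THF, 0 °C to rt; then CuBr·SMe2 (10 mol%), 3, −78 °C to rt
Reagents that add atoms: n-butyllithium, [Li]CCCC (lithium of 4 only)
Why: Directed ortho-metalation removes the C2–H flanked by both OMOM groups, and the copper-assisted SN2 allylation places the prenyl group between the two future 5- and 7-oxygens, which fixes the 6-prenyl regiochemistry.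

Step 3
Reactants: 5 1,3-bis(methoxymethoxy)-2-(3-methylbut-2-en-1-yl)benzene; 6 methyl chloroformate
Product: 8 methyl 2,4-bis(methoxymethoxy)-3-(3-methylbut-2-en-1-yl)benzoate, via aryllithium 7 (not isolated)
Conditions: s-BuLi, TMEDA, THF, −78 °C; then inverse addition to 6 (3 equiv), −78 °C
Reagents that add atoms: sec-butyllithium, [Li]C(C)CC (lithium of 7 only)
Why: A second directed ortho-metalation occurs at the only ring position still ortho to an OMOM group, and acylation of the aryllithium with excess chloroformate at low temperature stops at the ester.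

Step 4
Reactants: 8 methyl 2,4-bis(methoxymethoxy)-3-(3-methylbut-2-en-1-yl)benzoate
Product: 10 methyl 6-hydroxy-2,4-bis(methoxymethoxy)-3-(3-methylbut-2-en-1-yl)benzoate, via arylboronate 9 (not isolated)
Conditions: [Ir(OMe)(cod)]2 (1.5 mol%), P[3,5-(CF3)2C6H3]3 (6 mol%), B2pin2, octane, 80 °C; then H2O2 (30% aq), aq. NaHCO3, THF, 0 °C
Reagents that add atoms: bis(pinacolato)diboron, CC1(C)OB(OC1(C)C)B1OC(C)(C)C(C)(C)O1 (boryl group of 9 only); hydrogen peroxide, OO
Why: Ester-directed iridium-catalysed ortho C–H borylation delivers boron to C6 (the only C–H ortho to the ester, while C5 is hindered by its OMOM neighbour), and boronate oxidation with aryl migration from boron to oxygen gives the single free phenol that becomes O1.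

Step 5
Reactants: 2 1,3-bis(methoxymethoxy)benzene
Product: 11 1,5-dibromo-2,4-bis(methoxymethoxy)benzene
Conditions: NBS (2.1 equiv), MeCN, 0 °C to rt
Reagents that add atoms: N-bromosuccinimide, O=C1CCC(=O)N1Br
Why: Electrophilic aromatic bromination takes place at the two positions that are ortho/para to both OMOM groups, while C2 is shielded by its two flanking acetals.

Step 6
Reactants: 11 1,5-dibromo-2,4-bis(methoxymethoxy)benzene; 12 formaldehyde (as paraformaldehyde)
Product: 14 [5-bromo-2,4-bis(methoxymethoxy)phenyl]methanol, via aryllithium 13 (not isolated)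
Conditions: n-BuLi (1.0 equiv), THF, −78 °C; then (CH2O)n, −78 °C to rt
Reagents that add atoms: n-butyllithium, [Li]CCCC (lithium of 13 only)
Why: Bromine–lithium exchange stops after one exchange with one equivalent because the monolithio arene is deactivated towards a second, and 1,2-addition of the aryllithium to formaldehyde desymmetrises the dibromide.

Step 7
Reactants: 14 [5-bromo-2,4-bis(methoxymethoxy)phenyl]methanol; 15 sodium methoxide
Product: 16 [5-methoxy-2,4-bis(methoxymethoxy)phenyl]methanol
Conditions: NaOMe (5 equiv), CuBr (10 mol%), DMF/MeOH, 110 °C, sealed tube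
Reagents that add atoms: none
Why: Ullmann-type copper-catalysed C–O coupling of the aryl bromide with methoxide installs the 5'-methoxy group under basic conditions that leave the acetals and the benzylic alcohol untouched.

Step 8
Reactants: 10 methyl 6-hydroxy-2,4-bis(methoxymethoxy)-3-(3-methylbut-2-en-1-yl)benzoate; 16 [5-methoxy-2,4-bis(methoxymethoxy)phenyl]methanol
Product: 17 methyl 6-{[5-methoxy-2,4-bis(methoxymethoxy)phenyl]methoxy}-2,4-bis(methoxymethoxy)-3-(3-methylbut-2-en-1-yl)benzoate
Conditions: PPh3, DIAD, THF, 0 °C to rt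
Reagents that add atoms: none
Why: Mitsunobu etherification alkylates the acidic salicylate phenol at oxygen with the primary benzylic alcohol under neutral conditions compatible with ester, acetals and prenyl.

Step 9
Reactants: 17 the benzyl salicylate ether
Product: 18 rac-2-[5-methoxy-2,4-bis(methoxymethoxy)phenyl]-4,6-bis(methoxymethoxy)-5-(3-methylbut-2-en-1-yl)-1-benzofuran-3(2H)-one
Conditions: LDA (2.5 equiv), THF, −78 to 0 °C; degassed aq. NH4Cl work-up
Reagents that add atoms: none
Why: Anionic cyclisation (Dieckmann-type intramolecular acylation) closes the α-oxybenzylic carbanion 5-exo-trig onto the neighbouring ester, and the ketone is held as its enolate until work-up; C2 is racemic here, which is irrelevant because it becomes a radical centre in step 11.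

Step 10
Reactants: 18 the 2-arylbenzofuranone; 19 diiodomethane
Product: 20 rac-2-(iodomethyl)-2-[5-methoxy-2,4-bis(methoxymethoxy)phenyl]-4,6-bis(methoxymethoxy)-5-(3-methylbut-2-en-1-yl)-1-benzofuran-3(2H)-one
Conditions: K2CO3, CH2I2 (10 equiv), acetone, 45 °C, dark, argon
Reagents that add atoms: none
Why: Enolate C-alkylation (SN2) of the soft 3-oxidobenzofuran anion at C2 with the soft iodide in large excess gives a quaternary neopentyl-type iodide that can neither eliminate nor react a second time.

Step 11
Reactants: 20 the iodomethyl ketone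
Product: 21 (2S)-2-[5-methoxy-2,4-bis(methoxymethoxy)phenyl]-5,7-bis(methoxymethoxy)-6-(3-methylbut-2-en-1-yl)-2,3-dihydro-4H-chromen-4-one
Conditions: 4CzIPN (2 mol%), peptide thiol Boc-Cys-Pro-Aib-Phe-NHMe (free SH, 10 mol%; Pro of the opposite series to Cys and Phe; whichever peptide enantiomer delivers (2S)-21), Et3N (3 equiv), PhCF3/MeCN 4:1 (0.02 M), 450 nm LEDs, −20 °C, degassed
Reagents that add atoms: none
Why: Proposed new method: the α-aminoalkyl radical formed from Et3N by photoredox oxidation abstracts iodine from 20; the primary radical adds 3-exo to the C3 carbonyl, and the cyclopropyloxy radical opens by β-scission of the old C2–C3 bond (a 1,2-acyl shift) to the benzylic, oxygen-stabilised C2 radical of the chroman-4-one. That radical is too stabilised to take hydrogen from amine or solvent, so the S–H of the chiral thiol, hydrogen-bonded through its amide N–H groups to the C4 carbonyl, is the only competent donor and delivers hydrogen to one face to set C2 as S. The closest known reaction types are the Dowd–Beckwith ring expansion of 2-(halomethyl) β-keto esters with achiral hydrogen donors and enantioselective hydrogen-atom transfer from peptide thiols in photochemical deracemisation.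

Step 12
Reactants: 21 the tetra-MOM flavanone
Product: 22 Kushenol V, (2S)-2-(2,4-dihydroxy-5-methoxyphenyl)-5,7-dihydroxy-6-(3-methylbut-2-en-1-yl)-2,3-dihydro-4H-chromen-4-one
Conditions: HCl (1.25 M in MeOH), MeOH/THF, 0 °C to rt
Reagents that add atoms: none
Why: Acid-catalysed transacetalisation removes the four MOM groups as dimethoxymethane; low temperature and short time are chosen to avoid chroman formation from the prenyl group and ring-opening/racemisation at C2.

## Compound list

1 | resorcinol | Oc1cccc(O)c1 | starting material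
2 | 1,3-bis(methoxymethoxy)benzene | COCOc1cccc(OCOC)c1 | intermediate
3 | prenyl bromide (1-bromo-3-methylbut-2-ene) | CC(C)=CCBr | starting material
4 | [2,6-bis(methoxymethoxy)phenyl]lithium | [Li]c1c(OCOC)cccc1OCOC | intermediate
5 | 1,3-bis(methoxymethoxy)-2-(3-methylbut-2-en-1-yl)benzene | COCOc1cccc(OCOC)c1CC=C(C)C | intermediate
6 | methyl chloroformate | COC(Cl)=O | starting material
7 | [2,4-bis(methoxymethoxy)-3-(3-methylbut-2-en-1-yl)phenyl]lithium | [Li]c1ccc(OCOC)c(CC=C(C)C)c1OCOC | intermediate
8 | methyl 2,4-bis(methoxymethoxy)-3-(3-methylbut-2-en-1-yl)benzoate | COC(=O)c1ccc(OCOC)c(CC=C(C)C)c1OCOC | intermediate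
9 | methyl 2,4-bis(methoxymethoxy)-3-(3-methylbut-2-en-1-yl)-6-(4,4,5,5-tetramethyl-1,3,2-dioxaborolan-2-yl)benzoate | COC(=O)c1c(B2OC(C)(C)C(C)(C)O2)cc(OCOC)c(CC=C(C)C)c1OCOC | intermediate
10 | methyl 6-hydroxy-2,4-bis(methoxymethoxy)-3-(3-methylbut-2-en-1-yl)benzoate | COC(=O)c1c(O)cc(OCOC)c(CC=C(C)C)c1OCOC | intermediate
11 | 1,5-dibromo-2,4-bis(methoxymethoxy)benzene | COCOc1cc(OCOC)c(Br)cc1Br | intermediate
12 | formaldehyde (used as paraformaldehyde) | C=O | starting material
13 | [5-bromo-2,4-bis(methoxymethoxy)phenyl]lithium | [Li]c1cc(Br)c(OCOC)cc1OCOC | intermediate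
14 | [5-bromo-2,4-bis(methoxymethoxy)phenyl]methanol | OCc1cc(Br)c(OCOC)cc1OCOC | intermediate
15 | sodium methoxide | C[O-].[Na+] | starting material
16 | [5-methoxy-2,4-bis(methoxymethoxy)phenyl]methanol | OCc1cc(OC)c(OCOC)cc1OCOC | intermediate
17 | methyl 6-{[5-methoxy-2,4-bis(methoxymethoxy)phenyl]methoxy}-2,4-bis(methoxymethoxy)-3-(3-methylbut-2-en-1-yl)benzoate | COC(=O)c1c(OCc2cc(OC)c(OCOC)cc2OCOC)cc(OCOC)c(CC=C(C)C)c1OCOC | intermediate
18 | rac-2-[5-methoxy-2,4-bis(methoxymethoxy)phenyl]-4,6-bis(methoxymethoxy)-5-(3-methylbut-2-en-1-yl)-1-benzofuran-3(2H)-one | COCOc1cc2OC(c3cc(OC)c(OCOC)cc3OCOC)C(=O)c2c(OCOC)c1CC=C(C)C | intermediate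
19 | diiodomethane | ICI | starting material
20 | rac-2-(iodomethyl)-2-[5-methoxy-2,4-bis(methoxymethoxy)phenyl]-4,6-bis(methoxymethoxy)-5-(3-methylbut-2-en-1-yl)-1-benzofuran-3(2H)-one | COCOc1cc2OC(CI)(c3cc(OC)c(OCOC)cc3OCOC)C(=O)c2c(OCOC)c1CC=C(C)C | intermediate
21 | (2S)-2-[5-methoxy-2,4-bis(methoxymethoxy)phenyl]-5,7-bis(methoxymethoxy)-6-(3-methylbut-2-en-1-yl)-2,3-dihydro-4H-chromen-4-one | COc1cc([C@@H]2CC(=O)c3c(cc(OCOC)c(CC=C(C)C)c3OCOC)O2)c(OCOC)cc1OCOC | intermediate
22 | Kushenol V | COc1cc([C@@H]2CC(=O)c3c(cc(O)c(CC=C(C)C)c3O)O2)c(O)cc1O | target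

## Step count and risks

Total steps: 12. Longest linear sequence: 9 steps (1, 2, 3, 4, 8, 9, 10, 11, 12; the ring B branch 1, 5, 6, 7, 8–12 is equally long).

**Step 4 (ester-directed ortho-borylation).** The risk is borylation at C5 or a sluggish reaction of the crowded benzoate. The fallback sets out from 5 and comes back at 10. Sterically controlled borylation of 5 ([Ir(OMe)(cod)]2, 4,4'-di-tert-butyl-2,2'-bipyridine, B2pin2, hexane, 60 °C) at the only unhindered C–H gives the arylboronate F1. Oxidation in the same flask (H2O2, aq. NaHCO3) gives 3,5-bis(methoxymethoxy)-4-prenylphenol F2. Magnesium-phenoxide-directed ortho-formylation (MgCl2, Et3N, paraformaldehyde, MeCN, reflux) gives the salicylaldehyde F3, Pinnick oxidation (NaClO2, NaH2PO4, 2-methylbut-2-ene, t-BuOH/H2O) gives the salicylic acid F4, and TMSCHN2 in toluene/MeOH gives 10. Here the oxygen is placed first by sterics and the carbon then by the phenoxide, instead of the reverse.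

**Step 10 (C-iodomethylation).** The risk is O-alkylation of the ambident enolate or low conversion with diiodomethane. The fallback sets out from 18 and comes back at 20. Aldol hydroxymethylation (aq. formaldehyde, cat. Et3N, THF, 0 °C), which can only give a stable product by C–C bond formation, affords the 2-(hydroxymethyl) ketone F5. Triflation (Tf2O, 2,6-lutidine, CH2Cl2, −78 °C) gives the triflate F6, and displacement with NaI in acetone at 40 °C gives 20.

**Step 11 (proposed new ring expansion with enantioselective hydrogen-atom transfer).** The risks are low enantioselectivity, premature reduction of the primary radical to the 2-methyl compound, and a competing 1,2-aryl (neophyl) shift. The fallback uses known chemistry, sets out from 20 and comes back at 21. Classical tin-mediated Dowd–Beckwith ring expansion (Bu3SnH by slow addition, AIBN, benzene, 80 °C) gives the racemic flavanone, that is 21 together with its (2R)-enantiomer F7. Kinetic resolution by asymmetric transfer hydrogenation (RuCl(p-cymene)[(R,R)-TsDPEN], HCO2H/Et3N, EtOAc, rt, about 55% conversion) reduces the (2R)-ketone to the cis-(2R,4R)-flavan-4-ol F8 and leaves 21, which is separated by chromatography. The catalyst sense follows the usual facial rule for aryl ketones, and the (S,S)-catalyst is used if the sense proves opposite.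

## Further compounds

F1 | step 4 | 2-[3,5-bis(methoxymethoxy)-4-(3-methylbut-2-en-1-yl)phenyl]-4,4,5,5-tetramethyl-1,3,2-dioxaborolane | COCOc1cc(B2OC(C)(C)C(C)(C)O2)cc(OCOC)c1CC=C(C)C
F2 | step 4 | 3,5-bis(methoxymethoxy)-4-(3-methylbut-2-en-1-yl)phenol | COCOc1cc(O)cc(OCOC)c1CC=C(C)C
F3 | step 4 | 6-hydroxy-2,4-bis(methoxymethoxy)-3-(3-methylbut-2-en-1-yl)benzaldehyde | O=Cc1c(O)cc(OCOC)c(CC=C(C)C)c1OCOC
F4 | step 4 | 6-hydroxy-2,4-bis(methoxymethoxy)-3-(3-methylbut-2-en-1-yl)benzoic acid | OC(=O)c1c(O)cc(OCOC)c(CC=C(C)C)c1OCOC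
F5 | step 10 | rac-2-(hydroxymethyl)-2-[5-methoxy-2,4-bis(methoxymethoxy)phenyl]-4,6-bis(methoxymethoxy)-5-(3-methylbut-2-en-1-yl)-1-benzofuran-3(2H)-one | COCOc1cc2OC(CO)(c3cc(OC)c(OCOC)cc3OCOC)C(=O)c2c(OCOC)c1CC=C(C)C
F6 | step 10 | rac-{2-[5-methoxy-2,4-bis(methoxymethoxy)phenyl]-4,6-bis(methoxymethoxy)-5-(3-methylbut-2-en-1-yl)-3-oxo-2,3-dihydro-1-benzofuran-2-yl}methyl trifluoromethanesulfonate | COCOc1cc2OC(COS(=O)(=O)C(F)(F)F)(c3cc(OC)c(OCOC)cc3OCOC)C(=O)c2c(OCOC)c1CC=C(C)C
F7 | step 11 | (2R)-2-[5-methoxy-2,4-bis(methoxymethoxy)phenyl]-5,7-bis(methoxymethoxy)-6-(3-methylbut-2-en-1-yl)-2,3-dihydro-4H-chromen-4-one | COc1cc([C@H]2CC(=O)c3c(cc(OCOC)c(CC=C(C)C)c3OCOC)O2)c(OCOC)cc1OCOC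
F8 | step 11 | (2R,4R)-2-[5-methoxy-2,4-bis(methoxymethoxy)phenyl]-5,7-bis(methoxymethoxy)-6-(3-methylbut-2-en-1-yl)-3,4-dihydro-2H-chromen-4-ol | COc1cc([C@H]2C[C@@H](O)c3c(cc(OCOC)c(CC=C(C)C)c3OCOC)O2)c(OCOC)cc1OCOC
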